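The data stem from a simulated flask with constants of no real substance.

The flask asked about and the larch run are charged alike, so the flask is the larch run carried on from 60.0 min to 5.0 h.

all flasks: electrophile 1.5 M

| charge | nucleophile | remark | time |
|---|---|---|---|
| larch | 3 M | the very flask that is asked about, followed so far |  |
| flask | 3.00 M |  | 5.0 h |

larch run (percent of the electrophile charged)

| time / min | electrophile / % | target / % |
|---|---|---|
| 5.00 | 26.5 | 35.8 |
| 15.0 | 9.0 | 28.6 |
| 30.0 | 3.7 | 22.8 |
| 40.0 | 2.9 | 18.1 |
| 60.0 | 1.7 | 15.3 |

(each reading ± 1 percentage point)

- the earlier runs were read with a standard deviation of 1 percentage point
- the earlier runs do not show how much of nucleophile is bound; that part of a forecast is a guess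

- part of the electrophile that has reacted at 5.0 h
- share of the unused nucleophile that is free and not bound as protonated nucleophile, at 5.0 h

Follow one electrophile molecule through the flask. It meets nucleophile and becomes target, and the acid set free can hold another nucleophile as protonated nucleophile. In the larch run target falls from 35.8 % to 15.3 %. The reckoning here, not the forecast's, supposes that nucleophile takes the target too, which makes a bill of 3 nucleophile per electrophile going the whole way.

ceiling = nucleophile charged / (3 × electrophile charged) = 66.7 %

This nucleophile ceiling, the share of the charged electrophile that the nucleophile can pay for the whole way, stands below the whole charge, so nucleophile is the limiting reagent on this bill. Yet the larch run has used 98.3 % of its electrophile by 60.0 min, more than the ceiling, so part of it went a cheaper way. The reckoning puts the reacted part in the flask above that reading and gives no number for the free share.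

The forecast says 99.5 % reacted and 4 % free, and of the binding: “this is a guess and the range is wide”.

The flask gives 99.6 % reacted and 2.53 % free, on this scheme:

    electrophile + nucleophile → acid set free + target (k = 0.0930 /M/min)
    nucleophile + acid set free ⇌ protonated nucleophile, settled at all times (K = 1000 /M)
    nucleophile + target → over-reaction product (k = 0.0630 /M/min)
    nucleophile → decomposition product (k = 4.00 × 10⁻⁵ /min)
    2 electrophile → homo dimer (k = 0.0570 /M/min)

At 5.00 h the flask holds 62.3 % over-reaction product, less than the ceiling of 66.7 %, beside 6.96 % target and 30.4 % homo dimer. The neighbour flask with 0.60 M of electrophile has a ceiling of 167 %, more than its electrophile can use. On the same bill its 87.9 % of over-reaction product leaves 47.3 % of its nucleophile; that neighbour flask holds 47 % unbound, and its free share stands at 72.7 %.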